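**Strategy.** Ring A (C1, C2, C3, C4, C5, C10) is treated as a cyclohexene and cut at C1–C10 and C4–C5. A single intermolecular Diels–Alder reaction joins the C5=C10 alkene of a ring B cyclopentenone (C6 ketone) on a preformed B/C/D tricycle to tert-butyl (2Z)-2-methylpenta-2,4-dienoate (C1–C4, C18, C19). It closes ring A, sets the C4 quaternary centre and leaves a C2=C3 alkene for the late ene oxygenation to the 3-hydroxy-C1=C2 unit. The tricyclic enone comes from a first Diels–Alder reaction and a palladium-mediated ring D closure. The C6 ketone is afterwards relayed into C7 and a C5=C10 alkene onto which C19 lactonises.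

Key step: step 8

Remark: atoms carry gibberellane numbers (ring A C1–C5 and C10; ring B C5, C6, C8, C9, C10; ring C C8, C9, C11–C14; ring D C8, C14, C13, C16, C15; C7 carboxyl, C17 methylene, C18 methyl, C19 lactone carbonyl). α is the face of ring B that carries C11, C14 and the lactone oxygen; β is the face of H-9 and C15. Facial arguments assume the chair form of ring C, in which the C9–C10 bond is axial and the C14 methylene is pseudoaxial over the α face of ring B.

Step 1
Reactants: 1 (4R)-4-[(tert-butyldimethylsilyl)oxy]cyclopent-2-en-1-one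
Product: 2 (4R)-4-[(tert-butyldimethylsilyl)oxy]-2-iodocyclopent-2-en-1-one
Conditions: I2, pyridine, CH2Cl2, 0 °C to rt
Reagents that add atoms: iodine, II
Why: α-Iodination of the enone by the pyridine addition–iodination–elimination sequence (Baylis–Hillman-type) puts a coupling handle on C8 without touching the C10 stereocentre.

Step 2
Reactants: 2 (4R)-4-[(tert-butyldimethylsilyl)oxy]-2-iodocyclopent-2-en-1-one; 3 allyltributylstannane
Product: 4 (4R)-2-allyl-4-[(tert-butyldimethylsilyl)oxy]cyclopent-2-en-1-one
Conditions: PdCl2(PhCN)2 (cat.), AsPh3, CuI, NMP, rt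
Reagents that add atoms: none
Why: Stille coupling of the α-iodoenone with the allylstannane attaches the C15–C16=C17 unit to C8 under neutral conditions that spare the allylic silyl ether.

Step 3
Reactants: 4 (4R)-2-allyl-4-[(tert-butyldimethylsilyl)oxy]cyclopent-2-en-1-one; 5 2,3-bis[(trimethylsilyl)oxy]buta-1,3-diene
Product: 6 cis-fused hexahydroindenone bis(silyl enol ether) (rings B and C; allyl on C8, H-9 and the C10 silyloxy group all β)
Conditions: toluene, BHT (cat.), 140 °C, sealed tube
Reagents that add atoms: none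
Why: Thermal Diels–Alder reaction of the electron-rich symmetric diene with the enone closes ring C cis (C8 quaternary, H-9 syn to the allyl group), the diene adding to the face opposite the C10 silyloxy group, which fixes the absolute configuration of C8 and C9.

Step 4
Reactants: 6 cis-fused hexahydroindenone bis(silyl enol ether)
Product: 7 B/C/D tricyclic diketone (C6 and C12 ketones, 13-OSiMe3, 10β-OSi(t-Bu)Me2, exocyclic C16=C17)
Conditions: Pd(OAc)2 (1.1 equiv), MeCN, rt
Reagents that add atoms: none
Why: Palladium-promoted cycloalkenylation of a silyl enol ether, in which the enol carbon C13 adds to the palladium-bound allyl alkene in the 5-exo mode (preferred over 6-exo closure from C12) on the only face the one-carbon tether allows and β-hydride elimination gives the exocyclic C16=C17, while loss of the C12 silyl group unveils the C12 ketone and leaves the bridgehead C13 oxygen silylated.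

Step 5
Reactants: 7 B/C/D tricyclic diketone
Product: 8 B/C/D tricyclic enone (C5=C10 conjugated to the C6 ketone)
Conditions: DBU, CH2Cl2, 0 °C to rt
Reagents that add atoms: none
Why: E1cB elimination of the β-silyloxy ketone removes the now redundant C10 stereocentre and creates the cyclopentenone dienophile.

Step 6
Reactants: 9 tert-butyl 2-bromopropanoate; 10 diphenyl phosphite
Product: 11 tert-butyl 2-(diphenoxyphosphoryl)propanoate
Conditions: Et3N, CH2Cl2, 0 °C to rt
Reagents that add atoms: none
Why: Michaelis–Becker P-alkylation of the phosphite anion by the activated α-bromo ester gives the diaryl phosphonate needed for a Z-selective olefination, and its racemic stereocentre is destroyed in step 7.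

Step 7
Reactants: 11 tert-butyl 2-(diphenoxyphosphoryl)propanoate; 12 acrolein
Product: 14 tert-butyl (2Z)-2-methylpenta-2,4-dienoate, via sodium phosphonate carbanion 13 (not isolated)
Conditions: NaH, THF, 0 °C; then 12, −78 °C to 0 °C
Reagents that add atoms: none
Why: Horner–Wadsworth–Emmons olefination in the Ando variant, in which the electron-poor diaryl phosphonate makes collapse of the kinetically preferred adduct faster than its equilibration and so gives the Z-trisubstituted alkene, with the ester cis and the methyl group trans to the vinyl group.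

Step 8
Reactants: 8 B/C/D tricyclic enone; 14 tert-butyl (2Z)-2-methylpenta-2,4-dienoate
Product: 15 tetracyclic Diels–Alder adduct (tert-butyl 19-ester, C2=C3, H-5α, H-10α, rings A/B cis, C6 and C12 ketones)
Conditions: 14 (3 equiv), toluene, BHT (cat.), 150 °C, sealed tube
Reagents that add atoms: none
Why: The bonds C1–C10 and C4–C5 form in one concerted, asynchronous [4+2] cycloaddition in which the unsubstituted diene terminus C1 bonds to the enone β-carbon C10 ahead of the more congested C4–C5 bond to the α-carbon. The closest known reaction type is the thermal (or high-pressure) Diels–Alder reaction of 1-alkoxycarbonyl-1,3-dienes with cyclopent-2-enones, which gives the ortho adducts. Ring A is closed in the intermolecular [4+2] mode, suprafacial on both partners, and is therefore cis-fused to ring B. C5 and C10 arise by cis addition to the β face of the ring alkene, the convex face that carries only the pseudoaxial H-9 and the outward-turned C15, whereas the α face lies under the pseudoaxial C14 methylene of ring C; C4 is set by the endo rule (C6 carbonyl under the diene) acting on the Z-diene, which puts the outside methyl group cis to C6 and the inside ester on the convex face of ring A, the face that becomes α once C5 and C10 are flattened. The step needs regio-, endo- and π-facial selectivity, secured respectively by the matched orbital coefficients, by the ring carbonyl and by the shape of the cis-fused tricycle. Only the configuration at C4 must persist, because C5 and C10 are trigonalised and reset in steps 10, 12 and 13, and the isolated C16=C17 alkene and the two ketone carbonyls are not dienophiles under these conditions.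

Step 9
Reactants: 15 tetracyclic Diels–Alder adduct
Product: 17 C11=C12 tert-butyldimethylsilyl enol ether, via lithium enolate 16 (not isolated)
Conditions: LiN(iPr)2, THF, −78 °C; then t-BuMe2SiCl, HMPA, −78 °C to 0 °C
Reagents that add atoms: tert-butyldimethylsilyl chloride, CC(C)(C)[Si](C)(C)Cl
Why: Kinetic enolisation takes the unhindered C11 methylene next to the C12 ketone in preference to the neopentyl methine H-5, and O-silylation masks C12 as a flat enol ether that cannot compete in the next enolisation and places no axial group over ring C.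

Step 10
Reactants: 17 C11=C12 tert-butyldimethylsilyl enol ether
Product: 19 C5=C6 enol triflate, via potassium enolate 18 (not isolated)
Conditions: KN(SiMe3)2, THF, −78 °C to 0 °C; then PhNTf2, −78 °C to rt
Reagents that add atoms: N-phenylbis(trifluoromethanesulfonimide), O=S(=O)(N(c1ccccc1)S(=O)(=O)C(F)(F)F)C(F)(F)F
Why: The C6 ketone can enolise only towards C5 because C8 is quaternary, so O-sulfonylation of the potassium enolate gives the single enol triflate and erases the temporary C5 stereocentre.

Step 11
Reactants: 19 C5=C6 enol triflate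
Product: 20 α,β-unsaturated 7-ester (2-(trimethylsilyl)ethyl ester on C6, C5=C6)
Conditions: Pd(OAc)2 (cat.), PPh3, CO (1 atm), Et3N, Me3SiCH2CH2OH, DMF, 60 °C
Reagents that add atoms: carbon monoxide, [C-]#[O+]; 2-(trimethylsilyl)ethanol, C[Si](C)(C)CCO
Why: Palladium-catalysed alkoxycarbonylation of the enol triflate introduces C7 on C6 as a fluoride-cleavable ester.

Step 12
Reactants: 20 α,β-unsaturated 7-ester
Product: 22 β,γ-unsaturated 7-ester (C5=C10; 6α-ester), via lithium dienolate 21 (not isolated)
Conditions: LiN(iPr)2, HMPA, THF, −78 °C; then AcOH, −78 °C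
Reagents that add atoms: none
Why: γ-Deprotonation removes the pseudoaxial H-10α, which is aligned with the enoate π system and is reachable because C12 is trigonal, and kinetic α-protonation of the extended dienolate deconjugates it to the C5=C10 alkene, the proton entering C6 from the β face (the α face is screened by the pseudoaxial C14 methylene) to give the 6α-ester, which is corrected in step 15.

Step 13
Reactants: 22 β,γ-unsaturated 7-ester
Product: 23 6-epi 19,10-lactone (C2=C3, 12-ketone, 13-OH, 6α-ester)
Conditions: CF3CO2H, CH2Cl2, 0 °C; aq. NaHCO3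
Reagents that add atoms: none
Why: Acid-mediated lactonisation of a β,γ-unsaturated ester, in which protonation of the tetrasubstituted alkene at C5 from the β face gives the tertiary C10 cation that the α-oriented C19 tert-butyl ester captures with loss of isobutene, the only closure that gives a cis-fused γ-lactone (H-5β, 10α-oxygen, rings A/B trans), while the same acid hydrolyses the silyl enol ether to the C12 ketone and cleaves the tertiary trimethylsilyl ether.

Step 14
Reactants: 23 6-epi 19,10-lactone
Product: 24 12α-alcohol (12α,13-diol, 6α-ester)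
Conditions: NaBH4, MeOH/THF, −40 °C to −20 °C
Reagents that add atoms: none
Why: Chemoselective borohydride reduction of the ketone in which the axial trajectory over ring C is closed by the syn-axial lactone oxygen on C10, so hydride enters from the face of the C15–C16 bridge and gives the axial 12α-alcohol, which also removes the base-sensitive α-ketol before step 15.

Step 15
Reactants: 24 12α-alcohol
Product: 25 19,10-lactone with the 6β-ester (C2=C3, 12α,13-diol)
Conditions: KOt-Bu (0.3 equiv), t-BuOH/THF, 0 °C to rt; aq. NH4Cl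
Reagents that add atoms: none
Why: Base-mediated epimerisation through the ester enolate moves C7 to the β face, trans to the quaternary C4 across the C5–C6 bond and away from the pseudoaxial C14 methylene, which is the thermodynamically preferred arrangement.

Step 16
Reactants: 25 19,10-lactone with the 6β-ester
Product: 26 15α-alcohol
Conditions: SeO2 (cat.), t-BuOOH, CH2Cl2, rt
Reagents that add atoms: tert-butyl hydroperoxide, CC(C)(C)OO
Why: Riley allylic oxidation (ene reaction then [2,3]-sigmatropic shift) of the unhindered C16=C17 alkene functionalises its only allylic CH2 (C15) from the open exo face of ring D to give the 15α-alcohol, whereas the C2=C3 alkene would need selenium at the neopentyl C3.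

Step 17
Reactants: 26 15α-alcohol
Product: 27 15-ketone (cross-conjugated with C16=C17)
Conditions: MnO2 (activated, excess), CH2Cl2, rt
Reagents that add atoms: none
Why: Allylic oxidation with MnO2 touches only the C15 alcohol (the C12 alcohol is saturated and axial, the C13 alcohol tertiary) and gives the enone, which erases the wrong C15 configuration and deactivates the exocyclic alkene for the next step.

Step 18
Reactants: 27 15-ketone
Product: 29 3β-alcohol (C1=C2 alkene), via 3β-hydroperoxide 28 (not isolated)
Conditions: O2, tetraphenylporphyrin (cat.), visible light, CH2Cl2, −20 °C; then Me2S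
Reagents that add atoms: dioxygen, O=O
Why: Schenck ene reaction in which singlet oxygen can only bond to C3 with abstraction of H-1 (C4 bears no hydrogen), on the β face where H-1β is pseudoaxial and the lactone bridge does not interfere, and reduction of the hydroperoxide gives the 3β-hydroxy-C1=C2 unit while the electron-poor enone alkene stays inert.

Step 19
Reactants: 29 3β-alcohol
Product: 30 2-(trimethylsilyl)ethyl ester of the target gibberellin
Conditions: NaBH4, CeCl3·7H2O, MeOH, −78 °C
Reagents that add atoms: none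
Why: Luche 1,2-reduction of the enone by hydride attack from the open exo face of ring D gives the endo 15β-alcohol.

Step 20
Reactants: 30 2-(trimethylsilyl)ethyl ester of the target gibberellin
Product: 31 target gibberellin
Conditions: (Me2N)3S+ Me3SiF2−, DMF, 0 °C to rt; aq. NH4Cl
Reagents that add atoms: none
Why: Fluoride-induced β-elimination of ethene cleaves the 2-(trimethylsilyl)ethyl ester under near-neutral conditions that should spare the allylic lactone and the 3-hydroxy group.

**Compound list**

1 | (4R)-4-[(tert-butyldimethylsilyl)oxy]cyclopent-2-en-1-one | O=C1C=C[C@H](O[Si](C)(C)C(C)(C)C)C1 | starting material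
2 | (4R)-4-[(tert-butyldimethylsilyl)oxy]-2-iodocyclopent-2-en-1-one | O=C1C(I)=C[C@H](O[Si](C)(C)C(C)(C)C)C1 | intermediate
3 | allyltributylstannane | C=CC[Sn](CCCC)(CCCC)CCCC | starting material
4 | (4R)-2-allyl-4-[(tert-butyldimethylsilyl)oxy]cyclopent-2-en-1-one | O=C1C(CC=C)=C[C@H](O[Si](C)(C)C(C)(C)C)C1 | intermediate
5 | 2,3-bis[(trimethylsilyl)oxy]buta-1,3-diene | C=C(O[Si](C)(C)C)C(=C)O[Si](C)(C)C | starting material
6 | 7a-allyl-3-[(tert-butyldimethylsilyl)oxy]-5,6-bis[(trimethylsilyl)oxy]-2,3,3a,4,7,7a-hexahydro-1H-inden-1-one, cis-fused, allyl, H-3a and 3-silyloxy on one face | C=CC[C@]23CC(O[Si](C)(C)C)=C(O[Si](C)(C)C)C[C@H]2[C@H](O[Si](C)(C)C(C)(C)C)CC3=O | intermediate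
7 | B/C/D tricyclic diketone: C6 and C12 ketones, 13-trimethylsilyloxy, 10β-tert-butyldimethylsilyloxy, 16-methylene, H-9β | C=C1C[C@]23C[C@@]1(O[Si](C)(C)C)C(=O)C[C@H]2[C@H](O[Si](C)(C)C(C)(C)C)CC3=O | intermediate
8 | B/C/D tricyclic enone: C5=C10 conjugated to C6 ketone, C12 ketone, 13-trimethylsilyloxy, 16-methylene | C=C1C[C@]23C[C@@]1(O[Si](C)(C)C)C(=O)C[C@H]2C=CC3=O | intermediate
9 | tert-butyl 2-bromopropanoate (racemic) | CC(Br)C(=O)OC(C)(C)C | starting material
10 | diphenyl phosphite | O=[PH](Oc1ccccc1)Oc1ccccc1 | starting material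
11 | tert-butyl 2-(diphenoxyphosphoryl)propanoate (racemic) | CC(C(=O)OC(C)(C)C)P(=O)(Oc1ccccc1)Oc1ccccc1 | intermediate
12 | acrolein | C=CC=O | starting material
13 | sodium salt of the phosphonate carbanion of 11 | CC(=C([O-])OC(C)(C)C)P(=O)(Oc1ccccc1)Oc1ccccc1.[Na+] | intermediate
14 | tert-butyl (2Z)-2-methylpenta-2,4-dienoate | C=C/C=C(/C)C(=O)OC(C)(C)C | intermediate
15 | Diels–Alder adduct: ring A cis-fused on the β face of ring B (H-5α, H-10α, H-9β), 18-methyl and tert-butyl 19-ester on C4, C2=C3, C6 and C12 ketones, 13-trimethylsilyloxy, 16-methylene | C=C1C[C@]23C[C@@]1(O[Si](C)(C)C)C(=O)C[C@H]2[C@@H]2CC=C[C@@](C)(C(=O)OC(C)(C)C)[C@@H]2C3=O | intermediate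
16 | lithium C11=C12 enolate of 15 | C=C1C[C@]23C[C@@]1(O[Si](C)(C)C)C([O-])=C[C@H]2[C@@H]2CC=C[C@@](C)(C(=O)OC(C)(C)C)[C@@H]2C3=O.[Li+] | intermediate
17 | C11=C12 tert-butyldimethylsilyl enol ether of 15 (C6 ketone retained) | C=C1C[C@]23C[C@@]1(O[Si](C)(C)C)C(O[Si](C)(C)C(C)(C)C)=C[C@H]2[C@@H]2CC=C[C@@](C)(C(=O)OC(C)(C)C)[C@@H]2C3=O | intermediate
18 | potassium C5=C6 enolate of 17 | C=C1C[C@]23C[C@@]1(O[Si](C)(C)C)C(O[Si](C)(C)C(C)(C)C)=C[C@H]2[C@@H]2CC=C[C@@](C)(C(=O)OC(C)(C)C)C2=C3[O-].[K+] | intermediate
19 | C5=C6 enol triflate of 17 | C=C1C[C@]23C[C@@]1(O[Si](C)(C)C)C(O[Si](C)(C)C(C)(C)C)=C[C@H]2[C@@H]2CC=C[C@@](C)(C(=O)OC(C)(C)C)C2=C3OS(=O)(=O)C(F)(F)F | intermediate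
20 | C5=C6 unsaturated diester: 2-(trimethylsilyl)ethyl 7-ester, tert-butyl 19-ester, C11=C12 silyl enol ether, H-10α | C=C1C[C@]23C[C@@]1(O[Si](C)(C)C)C(O[Si](C)(C)C(C)(C)C)=C[C@H]2[C@@H]2CC=C[C@@](C)(C(=O)OC(C)(C)C)C2=C3C(=O)OCC[Si](C)(C)C | intermediate
21 | lithium dienolate (C7=C6, C5=C10) of 20 | C=C1C[C@]23C[C@@]1(O[Si](C)(C)C)C(O[Si](C)(C)C(C)(C)C)=C[C@H]2C2=C([C@](C)(C(=O)OC(C)(C)C)C=CC2)C3=C([O-])OCC[Si](C)(C)C.[Li+] | intermediate
22 | C5=C10 diester with H-6β (7-ester α), C11=C12 silyl enol ether, 13-trimethylsilyloxy | C=C1C[C@]23C[C@@]1(O[Si](C)(C)C)C(O[Si](C)(C)C(C)(C)C)=C[C@H]2C2=C([C@](C)(C(=O)OC(C)(C)C)C=CC2)[C@H]3C(=O)OCC[Si](C)(C)C | intermediate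
23 | 6-epi 19,10-lactone: C2=C3, 12-ketone, 13-hydroxy, 2-(trimethylsilyl)ethyl 7-ester on the α face, 16-methylene | C=C1C[C@]23C[C@@]1(O)C(=O)C[C@H]2[C@@]12CC=C[C@@](C)(C(=O)O1)[C@H]2[C@H]3C(=O)OCC[Si](C)(C)C | intermediate
24 | 12α-alcohol of 23 (12α,13-diol, 6α-ester) | C=C1C[C@]23C[C@@]1(O)[C@@H](O)C[C@H]2[C@@]12CC=C[C@@](C)(C(=O)O1)[C@H]2[C@H]3C(=O)OCC[Si](C)(C)C | intermediate
25 | 19,10-lactone with 6β-ester: C2=C3, 12α,13-diol, 2-(trimethylsilyl)ethyl 7-ester, 16-methylene | C=C1C[C@]23C[C@@]1(O)[C@@H](O)C[C@H]2[C@@]12CC=C[C@@](C)(C(=O)O1)[C@H]2[C@@H]3C(=O)OCC[Si](C)(C)C | intermediate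
26 | 15α-alcohol of 25 | C=C1[C@H](O)[C@]23C[C@@]1(O)[C@@H](O)C[C@H]2[C@@]12CC=C[C@@](C)(C(=O)O1)[C@H]2[C@@H]3C(=O)OCC[Si](C)(C)C | intermediate
27 | 15-ketone (16-methylene enone), C2=C3, 12α,13-diol | C=C1C(=O)[C@]23C[C@@]1(O)[C@@H](O)C[C@H]2[C@@]12CC=C[C@@](C)(C(=O)O1)[C@H]2[C@@H]3C(=O)OCC[Si](C)(C)C | intermediate
28 | 3β-hydroperoxide with C1=C2, 15-ketone | C=C1C(=O)[C@]23C[C@@]1(O)[C@@H](O)C[C@H]2[C@@]12C=C[C@H](OO)[C@@](C)(C(=O)O1)[C@H]2[C@@H]3C(=O)OCC[Si](C)(C)C | intermediate
29 | 3β-alcohol with C1=C2, 15-ketone | C=C1C(=O)[C@]23C[C@@]1(O)[C@@H](O)C[C@H]2[C@@]12C=C[C@H](O)[C@@](C)(C(=O)O1)[C@H]2[C@@H]3C(=O)OCC[Si](C)(C)C | intermediate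
30 | 2-(trimethylsilyl)ethyl ester of the target gibberellin | C=C1[C@@H](O)[C@]23C[C@@]1(O)[C@@H](O)C[C@H]2[C@@]12C=C[C@H](O)[C@@](C)(C(=O)O1)[C@H]2[C@@H]3C(=O)OCC[Si](C)(C)C | intermediate
31 | target gibberellin: 19,10-lactone 7-carboxylic acid with 3β-, 12α-, 13- and 15β-hydroxy groups, C1=C2 and 16-methylene | C=C1[C@@H](O)[C@]23C[C@@]1(O)[C@@H](O)C[C@H]2[C@@]12C=C[C@H](O)[C@@](C)(C(=O)O1)[C@H]2[C@@H]3C(=O)O | target

**Totals.** Total step count: 20. Longest linear sequence: 18 steps (steps 1–5 and 8–20; steps 6 and 7 make the diene).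

**Steps most likely to fail**

Step 8. The cycloaddition may be too slow, because the diene carries two substituents at its reacting terminus, one of them inside. The endo or π-facial preference may also be incomplete, which would erode the configuration at C4. The fallback sets out from 14 and 8 and returns at 15. Ester 14 is reduced with i-Bu2AlH to (2Z)-2-methylpenta-2,4-dien-1-ol F1, which is protected as its 4-methoxybenzyl ether F2 (4-methoxybenzyl 2,2,2-trichloroacetimidate, cat. camphorsulfonic acid). This electron-richer diene should undergo a Me2AlCl-promoted Diels–Alder reaction with 8 at −78 °C, with the same regio-, endo- and facial sense, to the 19-(4-methoxybenzyloxy) adduct F3. DDQ in buffered CH2Cl2 should release the 19-alcohol F4. Oxidation with SO3·pyridine, DMSO and Et3N should give the 19-aldehyde F5, and NaClO2 with NaH2PO4 and 2-methylbut-2-ene the 19-acid F6. Esterification with O-tert-butyl-N,N′-diisopropylisourea then gives 15.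

Step 18. The ene reaction of the cis-disubstituted C2=C3 alkene may stall at the neopentyl C3 terminus, or photo-oxidation may degrade the substrate. The fallback sets out from 27 and returns at 29. Dimethyldioxirane should epoxidise the C2=C3 alkene from the β face to the 2β,3β-epoxide F7, the enone alkene being inert. NaSePh (from PhSeH and NaH, THF/EtOH) should open the epoxide at C2 in the trans-diaxial sense and add to the enone terminus C17, giving the 2α,17-bis(phenylselanyl) 3β-alcohol F8. Oxidation with H2O2 and selenoxide syn-elimination, away from the carbinol carbon in ring A and back to the enone in ring D, should give 29.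

Step 13. Acid strong enough to protonate the C5=C10 alkene may also trigger cationic rearrangement of the 13-oxygenated C16=C17 bicycle or attack the 2-(trimethylsilyl)ethyl ester. The fallback sets out from 22 and returns at 23. HF·pyridine in THF at 0 °C should cleave the silyl enol ether and the trimethylsilyl ether without touching either ester and give the 12-keto 13-alcohol F9. Iodolactonisation (I2, NaHCO3, MeCN, 0 °C) should engage the tert-butyl ester under neutral conditions at the more electron-rich tetrasubstituted alkene and give the 5β-iodo 19,10-lactone F10. Radical deiodination (Bu3SnH, AIBN, benzene, 80 °C) should deliver hydrogen to C5 from the β face and give 23.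

**Further compounds**

F1 | step 8 | (2Z)-2-methylpenta-2,4-dien-1-ol | C=C/C=C(/C)CO
F2 | step 8 | 1-methoxy-4-({[(2Z)-2-methylpenta-2,4-dien-1-yl]oxy}methyl)benzene | C=C/C=C(/C)COCc1ccc(OC)cc1
F3 | step 8 | 19-(4-methoxybenzyloxy) analogue of adduct 15 (CH2O-4-methoxybenzyl in place of the tert-butyl ester) | C=C1C[C@]23C[C@@]1(O[Si](C)(C)C)C(=O)C[C@H]2[C@@H]2CC=C[C@@](C)(COCc4ccc(OC)cc4)[C@@H]2C3=O
F4 | step 8 | 19-alcohol analogue of adduct 15 | C=C1C[C@]23C[C@@]1(O[Si](C)(C)C)C(=O)C[C@H]2[C@@H]2CC=C[C@@](C)(CO)[C@@H]2C3=O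
F5 | step 8 | 19-aldehyde analogue of adduct 15 | C=C1C[C@]23C[C@@]1(O[Si](C)(C)C)C(=O)C[C@H]2[C@@H]2CC=C[C@@](C)(C=O)[C@@H]2C3=O
F6 | step 8 | 19-carboxylic acid analogue of adduct 15 | C=C1C[C@]23C[C@@]1(O[Si](C)(C)C)C(=O)C[C@H]2[C@@H]2CC=C[C@@](C)(C(=O)O)[C@@H]2C3=O
F7 | step 18 | 2β,3β-epoxide of 27 | C=C1C(=O)[C@]23C[C@@]1(O)[C@@H](O)C[C@H]2[C@@]12C[C@@H]4O[C@@H]4[C@@](C)(C(=O)O1)[C@H]2[C@@H]3C(=O)OCC[Si](C)(C)C
F8 | step 18 | 2α,17-bis(phenylselanyl) 3β-alcohol (16,17-dihydro, C16 epimers) | C([Se]c4ccccc4)C1C(=O)[C@]23C[C@@]1(O)[C@@H](O)C[C@H]2[C@@]12C[C@@H]([Se]c4ccccc4)[C@H](O)[C@@](C)(C(=O)O1)[C@H]2[C@@H]3C(=O)OCC[Si](C)(C)C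
F9 | step 13 | 12-keto 13-alcohol of 22 (C5=C10 diester, 6α-ester) | C=C1C[C@]23C[C@@]1(O)C(=O)C[C@H]2C2=C([C@](C)(C(=O)OC(C)(C)C)C=CC2)[C@H]3C(=O)OCC[Si](C)(C)C
F10 | step 13 | 5β-iodo 19,10-lactone with 12-ketone, 13-hydroxy and 6α-ester | C=C1C[C@]23C[C@@]1(O)C(=O)C[C@H]2[C@@]12CC=C[C@@](C)(C(=O)O1)[C@@]2(I)[C@H]3C(=O)OCC[Si](C)(C)C
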